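(The constants used here were set for the occasion; the run is a simulation.)

A small charge of substrate meets a large excess of reagent in the set-ups below, and I want to know where each mole of it ends.

| flask | substrate | reagent | remark | time |
|---|---|---|---|---|
| south-west | 0.10 M | 5.00 equiv | one stirred flow tank at steady state, fed with the mixture as stated, mean residence time 6.0 h |  |
| south | 0.10 M | 5.00 equiv (fed, over 4.80 h) | all but reagent at the start; reagent goes in evenly over 4.80 h, the run ends at 6.0 h | 6.0 h |
| south-east | 0.10 M (fed, over 4.80 h) | 5.00 equiv | a stirred flask in which substrate is dosed at a steady rate over 4.80 h without added volume, worked up at 6.0 h | 6.0 h |
| north-west | 0.10 M | 5.00 equiv | a closed flask charged with all of it at once and left for 6.0 h | 6.0 h |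

    substrate + reagent → target, rate k1*[substrate]*[reagent]^1.5 (k1 = 2.0 M⁻¹·⁵ h⁻¹)
    substrate ⇌ dormant form (K2 = 1.7, k2 = 0.42 h⁻¹)
    target ⇌ isomer of the product (K3 = 0.51, k3 = 0.20 h⁻¹)

* the set-up with the highest amount of target at the outlet or at the end, in percent of the substrate put in ("none" if the first two lie within 2 percentage points) (south-west / south / south-east / north-west / none)
* amount of target at the outlet or at the end, in percent of the substrate put in, south-west
* amount of target at the outlet or at the end, in percent of the substrate put in, south
* amount of target at the outlet or at the end, in percent of the substrate put in, south-east
* amount of target at the outlet or at the end, in percent of the substrate put in, north-west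

- the stated concentrations are those of everything mixed, before any reaction; amounts are the same in each set-up
- the feed brings no volume worth counting
- run time (south): 6.0 h

**The branch.** Substrate is the limiting reagent, so I keep the books on it. A free mole either goes to target or moves forward to dormant form, and dividing these two rates removes time and substrate concentration, which leaves reagent strength. At full charge the ratio is 1.68. I call it S: the rate of making target over the forward rate of loss to dormant form, a selectivity factor.

**The ledger.** In north-west I hold S there, with reagent at 5.00 equiv. On first pass, 62.7% of the charge enters the target side and the rest parks as dormant form. Parked moles return at 0.247 h⁻¹, so, counting them as parked from the start, I reckon 77.3% of them back within 6.0 h. They split by S again, adding 18.1% of the charge. The target side closes at 80.8%, and 19.2% stays unbooked as substrate or dormant form. Target and isomer of the product relax with a half-life of 1.17 h, shorter than the run, so I split that side by 0.51. This books 53.5% as target.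

**The order.** In south, with the reagent dose half in at 2.40 h, S is at most 0.595 at that moment, less than at full charge, so I rank south below the other flasks I rank. South-east has its reagent in from the start, but its last substrate has 1.20 h to return, less than the 6.0 h of north-west, so I put it between south and north-west. I leave the tank south-west unbooked.

**The result.** The forecast names north-west, with 46.5%, 36%, 49% and 52% for south-west, south, south-east and north-west, and says “feeding reagent slowly does worst”. The simulation gives north-west, with 46.6%, 36.7%, 49.2% and 53.3% in that order. At 6.00 h the north-west books close at 5.46% substrate, 18.5% dormant form, 53.3% target and 22.8% isomer of the product. My target side of 80.8% stands above the 76.1% there, while isomer of the product over target reads 0.428, below my 0.51, so these two differences pull opposite ways on my 53.5%.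

**Thinner flask.** Take north-west with 0.025 M substrate and the same equivalents. The reagent is thinner too, so S falls to 0.210. I reckon 17.4% on first pass, the returning moles raise the target side to 28.5%, and the same split books 18.9% as target. That flask gives 16.6% target, with 6.16% isomer of the product, 27.3% substrate and 50.0% dormant form at 6.00 h.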